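## Retrosynthetic overview
1. Odoratisol A ⇒ remove the TIPS group and cut the C5–propenyl bond (Suzuki coupling on a C5 boronate made by sterically governed C–H borylation). This leaves a 7-methoxy-2-aryl-3-methyl-2,3-dihydrobenzofuran.
2. ⇒ O-methylation of the 7-phenol. The phenol comes from a gold-catalysed furan–yne benzannulation that forms C3a–C7a and C6–C7 and moves the furan oxygen to C7.
3. Furyl ynol ether ⇒ (1S,2R)-1-aryl-2-(furan-2-yl)propan-1-ol plus trichloroethylene, which supplies C7a and C7.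
4. Alcohol ⇒ racemic α-furyl ketone; a dynamic kinetic asymmetric hydrogenation sets both stereocentres. Ketone ⇒ O-TIPS syringaldehyde plus 2-vinylfuran by branched hydroacylation.
5. Ring order: aryl ring C is bought. The furan is bought and consumed. Benzene ring A and dihydrofuran ring B close together in step 5.

Assumption: stabilised 2-vinylfuran and isomerically pure (E)-1-bromoprop-1-ene are bought. Numbering is that of 2,3-dihydro-1-benzofuran (O1, C2, C3, C3a, C4–C7, C7a).

## Route

Step 1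
Reactants: 1 syringaldehyde
Product: 2 3,5-dimethoxy-4-[(triisopropylsilyl)oxy]benzaldehyde
Conditions: TIPSCl, imidazole, DMAP (cat.), DMF, rt to 40 °C
Reagents that add atoms: chlorotriisopropylsilane (TIPSCl), CC(C)[Si](Cl)(C(C)C)C(C)C
Why: Imidazole-promoted silyl ether formation masks the only acidic OH against KH, n-BuLi and MeI, the TIPS group flanked by two methoxy groups resists the basic steps ahead, and no stereocentre is formed.

Step 2
Reactants: 2 3,5-dimethoxy-4-[(triisopropylsilyl)oxy]benzaldehyde; 3 2-vinylfuran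
Product: 4 (±)-1-{3,5-dimethoxy-4-[(triisopropylsilyl)oxy]phenyl}-2-(furan-2-yl)propan-1-one
Conditions: Ni(cod)2 (10 mol %), IMes (12 mol %), 3 (1.5 equiv), 1,4-dioxane, 80 °C
Reagents that add atoms: none
Why: Branched-selective hydroacylation of a vinyl(hetero)arene under zerovalent nickel/NHC catalysis passes the aldehyde hydrogen to the alkene terminus and couples the acyl group to the η3-furfuryl carbon, and the new stereocentre is left racemic on purpose because it is base-labile and is fixed in step 3.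

Step 3
Reactants: 4 (±)-1-{3,5-dimethoxy-4-[(triisopropylsilyl)oxy]phenyl}-2-(furan-2-yl)propan-1-one
Product: 5 (1S,2R)-1-{3,5-dimethoxy-4-[(triisopropylsilyl)oxy]phenyl}-2-(furan-2-yl)propan-1-ol
Conditions: RuCl2[(R)-xylbinap][(R)-daipen] (0.5 mol %), KOtBu (5 mol %), H2 (10 atm), i-PrOH, 25 °C
Reagents that add atoms: none
Why: In this Noyori asymmetric hydrogenation under dynamic kinetic resolution KOtBu racemises the acidic α-furyl centre faster than reduction, the (R,R)-catalyst (which gives (S)-aryl carbinols) reduces one ketone enantiomer only, and both stereocentres are therefore set here in the Felkin-type relative configuration that maps onto the trans ring, with furan and silyl ether untouched.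

Step 4
Reactants: 5 (1S,2R)-1-{3,5-dimethoxy-4-[(triisopropylsilyl)oxy]phenyl}-2-(furan-2-yl)propan-1-ol; 6 trichloroethylene
Product: 9 {4-[(1S,2R)-1-(ethynyloxy)-2-(furan-2-yl)propyl]-2,6-dimethoxyphenoxy}triisopropylsilane, via dichlorovinyl ether 7 (not isolated), via lithium alkoxyacetylide 8 (not isolated)
Conditions: KH, THF, 0 °C; 6 (1.1 equiv), −50 °C to rt; n-BuLi (2.5 equiv), −78 to −40 °C; MeOH, −78 °C; cold work-up, used at once
Reagents that add atoms: none
Why: In the Greene ynol ether synthesis the potassium alkoxide adds anti to dichloroacetylene released from 6, n-BuLi then effects β-elimination and chlorine–lithium exchange, and protonation gives the terminal ynol ether, so only the O–H bond of 5 changes and both stereocentres are retained.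

Step 5
Reactants: 9 {4-[(1S,2R)-1-(ethynyloxy)-2-(furan-2-yl)propyl]-2,6-dimethoxyphenoxy}triisopropylsilane
Product: 11 {4-[(2S,3S)-7-methoxy-3-methyl-2,3-dihydro-1-benzofuran-2-yl]-2,6-dimethoxyphenoxy}triisopropylsilane, via 7-phenol 10 (not isolated)
Conditions: IPrAuNTf2 (3 mol %), 4 Å MS, CH2Cl2, −20 °C to rt; evaporate; K2CO3, MeI, acetone, 45 °C
Reagents that add atoms: iodomethane, CI
Why: In this gold-catalysed furan–yne phenol synthesis (Hashmi type) on an alkynyl ether, monovalent gold makes the oxygen-bearing alkyne carbon (C7a) electrophilic, furan C2 (C3a) attacks it 5-exo, and the furan opens and recloses with its oxygen transposed to the alkyne terminus (C7, directed by the O1 donor), so benzene ring A and dihydrofuran ring B close in one operation with the tether stereocentres becoming (2S,3S), and Williamson methylation caps the air-sensitive phenol.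

Step 6
Reactants: 11 {4-[(2S,3S)-7-methoxy-3-methyl-2,3-dihydro-1-benzofuran-2-yl]-2,6-dimethoxyphenoxy}triisopropylsilane; 12 (E)-1-bromoprop-1-ene
Product: 15 odoratisol A, via C5 pinacol boronate 13 (not isolated), via O-TIPS odoratisol A 14 (not isolated)
Conditions: [Ir(OMe)(cod)]2 (2 mol %), dtbpy (4 mol %), B2pin2 (1.0 equiv), THF, 80 °C; then 12 (2 equiv), Pd(dppf)Cl2 (5 mol %), K3PO4, H2O, 60 °C, sealed; then TBAF, rt
Reagents that add atoms: bis(pinacolato)diboron, CC1(C)OB(OC1(C)C)B1OC(C)(C)C(C)(C)O1 (its boryl group is carried only by 13)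
Why: Sterically governed iridium-catalysed C–H borylation selects C5, the only aryl C–H in the molecule without an ortho substituent, Suzuki–Miyaura coupling then transfers the propenyl group with retention of the E geometry, and fluoride desilylation frees the syringyl phenol without touching C2 or C3.

## Compound list
1 | syringaldehyde | O=Cc1cc(OC)c(O)c(OC)c1 | starting material
2 | 3,5-dimethoxy-4-[(triisopropylsilyl)oxy]benzaldehyde | O=Cc1cc(OC)c(O[Si](C(C)C)(C(C)C)C(C)C)c(OC)c1 | intermediate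
3 | 2-vinylfuran | C=Cc1ccco1 | starting material
4 | (±)-1-{3,5-dimethoxy-4-[(triisopropylsilyl)oxy]phenyl}-2-(furan-2-yl)propan-1-one | CC(c1ccco1)C(=O)c1cc(OC)c(O[Si](C(C)C)(C(C)C)C(C)C)c(OC)c1 | intermediate
5 | (1S,2R)-1-{3,5-dimethoxy-4-[(triisopropylsilyl)oxy]phenyl}-2-(furan-2-yl)propan-1-ol | c1ccc(o1)[C@H](C)[C@@H](c1cc(OC)c(O[Si](C(C)C)(C(C)C)C(C)C)c(OC)c1)O | intermediate
6 | trichloroethylene | ClC=C(Cl)Cl | starting material
7 | (E)-1,2-dichlorovinyl ether of 5 | c1ccc(o1)[C@H](C)[C@@H](c1cc(OC)c(O[Si](C(C)C)(C(C)C)C(C)C)c(OC)c1)O/C(Cl)=C\Cl | intermediate (not isolated)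
8 | lithium alkoxyacetylide of 9 | c1ccc(o1)[C@H](C)[C@@H](c1cc(OC)c(O[Si](C(C)C)(C(C)C)C(C)C)c(OC)c1)OC#C[Li] | intermediate (not isolated)
9 | {4-[(1S,2R)-1-(ethynyloxy)-2-(furan-2-yl)propyl]-2,6-dimethoxyphenoxy}triisopropylsilane | c1ccc(o1)[C@H](C)[C@@H](c1cc(OC)c(O[Si](C(C)C)(C(C)C)C(C)C)c(OC)c1)OC#C | intermediate
10 | (2S,3S)-2-{3,5-dimethoxy-4-[(triisopropylsilyl)oxy]phenyl}-3-methyl-2,3-dihydro-1-benzofuran-7-ol | c1cc(O)c2c(c1)[C@H](C)[C@@H](c1cc(OC)c(O[Si](C(C)C)(C(C)C)C(C)C)c(OC)c1)O2 | intermediate (not isolated)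
11 | {4-[(2S,3S)-7-methoxy-3-methyl-2,3-dihydro-1-benzofuran-2-yl]-2,6-dimethoxyphenoxy}triisopropylsilane | c1cc(OC)c2c(c1)[C@H](C)[C@@H](c1cc(OC)c(O[Si](C(C)C)(C(C)C)C(C)C)c(OC)c1)O2 | intermediate
12 | (E)-1-bromoprop-1-ene | C/C=C/Br | starting material
13 | C5 pinacol boronate of 11 | CC1(C)OB(OC1(C)C)c1cc(OC)c2c(c1)[C@H](C)[C@@H](c1cc(OC)c(O[Si](C(C)C)(C(C)C)C(C)C)c(OC)c1)O2 | intermediate (not isolated)
14 | O-TIPS odoratisol A | C/C=C/c1cc(OC)c2c(c1)[C@H](C)[C@@H](c1cc(OC)c(O[Si](C(C)C)(C(C)C)C(C)C)c(OC)c1)O2 | intermediate (not isolated)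
15 | odoratisol A, (2S,3S) | C/C=C/c1cc(OC)c2c(c1)[C@H](C)[C@@H](c1cc(OC)c(O)c(OC)c1)O2 | target

## Step count
Total steps: 6. Longest linear sequence: 6 (1 → 2 → 4 → 5 → 9 → 11 → 15).

## Steps most likely to fail, and fallbacks

**Step 5 (gold benzannulation).**
- The benzylic C–O bond of the activated ynol ether may ionise.
- The dimethoxyaryl ring may attack the alkyne in place of the furan.
- Traces of water would hydrate 9 to the acetate.

In the fallback, ring A is brought in as an arene and only the O1–C7a bond is closed. It sets out from 2. EtMgBr addition gives the carbinol 1-{3,5-dimethoxy-4-[(triisopropylsilyl)oxy]phenyl}propan-1-ol F1. Dess–Martin oxidation gives the propiophenone F2. Palladium-catalysed α-arylation (Pd2(dba)3, XPhos, K3PO4, toluene, 80 °C) with 1-bromo-2-chloro-3-methoxybenzene gives the racemic chloroaryl ketone F3. The dynamic kinetic hydrogenation of step 3 gives the (1S,2S)-chloro alcohol F4. Intramolecular C–O coupling (Pd(OAc)2, t-BuBrettPhos, Cs2CO3, toluene, 90 °C) closes ring B with both stereocentres retained. The fallback comes back to the route at 11.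

**Step 4 (ynol ether).** The hindered alkoxide may add poorly. Compound 9 can also rearrange sigmatropically or lose ketene on warming. In the fallback, the two alkyne carbons are put on one at a time. It sets out from 5. Formylation (HCO2H, DCC, DMAP, CH2Cl2) gives the formate ester F5. Wittig-type dichloromethylenation (PPh3, CCl4, THF, reflux) gives the 2,2-dichlorovinyl ether F6. n-BuLi (2.2 equiv, −78 °C) then effects elimination and chlorine–lithium exchange. The fallback comes back to the route at 8.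

**Step 2 (nickel hydroacylation).** Tishchenko dimerisation of 2 or oligomerisation of 3 may win. In the fallback, the acyl donor becomes an anhydride and the nucleophile a chiral furfuryl copper species. It sets out from 2 and 3. Pinnick oxidation (NaClO2, NaH2PO4, 2-methyl-2-butene) gives the benzoic acid F7. DCC (0.5 equiv) gives the symmetrical anhydride F8. Copper hydride catalysis (Cu(OAc)2, (S,S)-Ph-BPE or its antipode as a first run dictates, (MeO)2MeSiH, THF, 40 °C, NH4F work-up) hydrocuprates 3 and acylates it to the (S)-ketone F9. The same pot reduces F9 in the Felkin sense. The fallback comes back to the route at 5, so step 3 is bypassed.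

## Further compounds
F1 | step 5 | 1-{3,5-dimethoxy-4-[(triisopropylsilyl)oxy]phenyl}propan-1-ol (racemic) | CCC(O)c1cc(OC)c(O[Si](C(C)C)(C(C)C)C(C)C)c(OC)c1
F2 | step 5 | 1-{3,5-dimethoxy-4-[(triisopropylsilyl)oxy]phenyl}propan-1-one | CCC(=O)c1cc(OC)c(O[Si](C(C)C)(C(C)C)C(C)C)c(OC)c1
F3 | step 5 | (±)-2-(2-chloro-3-methoxyphenyl)-1-{3,5-dimethoxy-4-[(triisopropylsilyl)oxy]phenyl}propan-1-one | CC(C(=O)c1cc(OC)c(O[Si](C(C)C)(C(C)C)C(C)C)c(OC)c1)c1cccc(OC)c1Cl
F4 | step 5 | (1S,2S)-2-(2-chloro-3-methoxyphenyl)-1-{3,5-dimethoxy-4-[(triisopropylsilyl)oxy]phenyl}propan-1-ol | COc1cccc([C@H](C)[C@@H](c2cc(OC)c(O[Si](C(C)C)(C(C)C)C(C)C)c(OC)c2)O)c1Cl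
F5 | step 4 | formate ester of 5 | c1ccc(o1)[C@H](C)[C@@H](c1cc(OC)c(O[Si](C(C)C)(C(C)C)C(C)C)c(OC)c1)OC=O
F6 | step 4 | 2,2-dichlorovinyl ether of 5 | c1ccc(o1)[C@H](C)[C@@H](c1cc(OC)c(O[Si](C(C)C)(C(C)C)C(C)C)c(OC)c1)OC=C(Cl)Cl
F7 | step 2 | 3,5-dimethoxy-4-[(triisopropylsilyl)oxy]benzoic acid | OC(=O)c1cc(OC)c(O[Si](C(C)C)(C(C)C)C(C)C)c(OC)c1
F8 | step 2 | 3,5-dimethoxy-4-[(triisopropylsilyl)oxy]benzoic anhydride | O=C(OC(=O)c1cc(OC)c(O[Si](C(C)C)(C(C)C)C(C)C)c(OC)c1)c1cc(OC)c(O[Si](C(C)C)(C(C)C)C(C)C)c(OC)c1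
F9 | step 2 | (S)-1-{3,5-dimethoxy-4-[(triisopropylsilyl)oxy]phenyl}-2-(furan-2-yl)propan-1-one | c1ccc(o1)[C@H](C)C(=O)c1cc(OC)c(O[Si](C(C)C)(C(C)C)C(C)C)c(OC)c1
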